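**Retrosynthetic overview**
1. Target ⇒ macrocyclic lactone 28 (C4‑OTBS, C5‑OPMB) by ordered late acylation: the hindered (2S,3R)-epoxy acid 24 (Sharpless epoxidation of tiglyl alcohol) goes on C4‑OH first, the acetate on C5‑OH last.
2. Ten-membered carbocycle (formed last) ⇒ ring-closing metathesis of diene lactone 27, closing the C9=C10 Z-trisubstituted olefin.
3. cis-α-Methylene-γ-butyrolactone (formed first) ⇒ intermolecular indium-mediated Barbier 2-(methoxycarbonyl)allylation of 3-methylbut-3-enal 20 with (Z)-bromide 18; this makes C3a–C11a and both of its stereocentres.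
4. Bromide 18 ⇒ Baylis–Hillman adduct of aldehyde 15, then SN2′ bromination; 15 ⇒ (R)-glycerate acetonide 1 via ynone transfer hydrogenation (C5, anti) and hydroxyl-directed anti-carbomagnesiation/allylation (C6=C7 Z-olefin).

Assumption: ring positions use the cyclodeca[b]furan numbering of the target (O1, C2, C3, C3a, C4 … C11, C11a); organometallic intermediates are drawn as monomers and spent metal reagents as their simplest salts.

**Route**

Step 1
Reactants: 1 methyl (4R)-2,2-dimethyl-1,3-dioxolane-4-carboxylate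
Product: 2 (4R)-N-methoxy-N,2,2-trimethyl-1,3-dioxolane-4-carboxamide
Conditions: MeNH(OMe)·HCl, i-PrMgCl, THF, −20 → 0 °C
Reagents that add atoms: N,O-dimethylhydroxylamine hydrochloride, CNOC.Cl
Why: Weinreb aminolysis of the ester by the pre-formed magnesium amide at low temperature leaves the α-alkoxy centre (target C4, from the chiral pool) untouched.

Step 2
Reactants: 2 Weinreb amide; 3 ethynyltrimethylsilane
Product: 5 1-[(4R)-2,2-dimethyl-1,3-dioxolan-4-yl]-3-(trimethylsilyl)prop-2-yn-1-one, via lithium (trimethylsilyl)acetylide 4 (not isolated)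
Conditions: 3, n-BuLi, THF, −78 °C; then 2, −78 → −20 °C; aq. NH4Cl
Reagents that add atoms: none
Why: Acetylide addition to a Weinreb amide stops at the ketone because the chelated tetrahedral adduct survives until work-up.

Step 3
Reactants: 5 ynone
Product: 6 (1S)-1-[(4R)-2,2-dimethyl-1,3-dioxolan-4-yl]-3-(trimethylsilyl)prop-2-yn-1-ol
Conditions: Ru[(R,R)-TsNCH(Ph)CH(Ph)NH](p-cymene) (2 mol%), i-PrOH, rt
Reagents that add atoms: none
Why: Noyori asymmetric transfer hydrogenation under catalyst control (the (S,S)-catalyst gives (S)-alkynyl methyl carbinols, so the (R,R)-catalyst gives the 1S carbinol here, where the dioxolanyl outranks the alkynyl group) sets target C5 anti to the neighbouring oxygen.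

Step 4
Reactants: 6 silyl alkynol
Product: 7 (1S)-1-[(4R)-2,2-dimethyl-1,3-dioxolan-4-yl]prop-2-yn-1-ol
Conditions: K2CO3 (cat.), MeOH, rt
Reagents that add atoms: none
Why: Base-catalysed methanolysis of the C(sp)–Si bond (protodesilylation) frees the terminal alkyne without affecting the acetonide or the carbinol.

Step 5
Reactants: 7 propargylic alcohol; 8 allyl bromide
Product: 10 (1S,2Z)-1-[(4R)-2,2-dimethyl-1,3-dioxolan-4-yl]-2-methylhexa-2,5-dien-1-ol, via cyclic vinylmagnesium alkoxide 9 (not isolated)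
Conditions: MeMgBr (4 equiv), CuI (20 mol%), Et2O/THF, −10 °C → rt; then 8, 0 °C → rt; aq. NH4Cl
Reagents that add atoms: methylmagnesium bromide, C[Mg]Br
Why: Duboudin hydroxyl-directed anti-carbomagnesiation puts methyl on the proximal alkyne carbon and magnesium cis to the carbinol in a five-membered chelate, and copper-mediated allylation with retention fixes the Z olefin (target C6=C7) and the skipped diene.

Step 6
Reactants: 10 dienol
Product: 11 (4R)-4-{(1S,2Z)-1-[(4-methoxybenzyl)oxy]-2-methylhexa-2,5-dien-1-yl}-2,2-dimethyl-1,3-dioxolane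
Conditions: NaH, PMBCl, n-Bu4NI (cat.), THF/DMF, 0 °C → rt
Reagents that add atoms: 4-methoxybenzyl chloride, COc1ccc(CCl)cc1
Why: Williamson etherification protects the C5 oxygen with a group that survives acid, fluoride and metathesis and is removed oxidatively at the end.

Step 7
Reactants: 11 PMB ether acetonide
Product: 12 (2R,3S,4Z)-3-[(4-methoxybenzyl)oxy]-4-methylocta-4,7-diene-1,2-diol
Conditions: AcOH/H2O/THF (4:1:1), 45 °C
Reagents that add atoms: none
Why: Mild acid hydrolysis removes the terminal isopropylidene acetal while the PMB ether and the skipped diene are stable.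

Step 8
Reactants: 12 diol
Product: 13 (2R,3S,4Z)-1,2-bis[(tert-butyldimethylsilyl)oxy]-3-[(4-methoxybenzyl)oxy]-4-methylocta-4,7-diene
Conditions: TBSOTf (2.5 equiv), 2,6-lutidine, CH2Cl2, −78 → 0 °C
Reagents that add atoms: tert-butyldimethylsilyl trifluoromethanesulfonate, CC(C)(C)[Si](C)(C)OS(=O)(=O)C(F)(F)F
Why: The silyl triflate silylates both the primary and the hindered secondary hydroxyl cleanly.

Step 9
Reactants: 13 bis-silyl ether
Product: 14 (2R,3S,4Z)-2-[(tert-butyldimethylsilyl)oxy]-3-[(4-methoxybenzyl)oxy]-4-methylocta-4,7-dien-1-ol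
Conditions: HF·pyridine, pyridine, THF, 0 °C
Reagents that add atoms: none
Why: Buffered HF·pyridine cleaves the unhindered primary silyl ether much faster than the secondary one.

Step 10
Reactants: 14 primary alcohol
Product: 15 (2S,3S,4Z)-2-[(tert-butyldimethylsilyl)oxy]-3-[(4-methoxybenzyl)oxy]-4-methylocta-4,7-dienal
Conditions: Dess–Martin periodinane, pyridine, CH2Cl2, 0 °C → rt; used crude
Reagents that add atoms: none
Why: Dess–Martin oxidation is neutral and gives the α-silyloxy aldehyde without epimerisation or olefin migration.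

Step 11
Reactants: 15 aldehyde; 16 methyl acrylate
Product: 17 methyl (3RS,4R,5S,6Z)-4-[(tert-butyldimethylsilyl)oxy]-3-hydroxy-5-[(4-methoxybenzyl)oxy]-6-methyl-2-methylidenedeca-6,9-dienoate
Conditions: DABCO (1 equiv), 16 (excess), MeOH (cat.), rt, 3–5 d
Reagents that add atoms: none
Why: Morita–Baylis–Hillman reaction of an activated α-alkoxy aldehyde; the new carbinol configuration does not matter because it is erased in step 12.

Step 12
Reactants: 17 Baylis–Hillman adduct
Product: 18 methyl (2Z,4R,5S,6Z)-2-(bromomethyl)-4-[(tert-butyldimethylsilyl)oxy]-5-[(4-methoxybenzyl)oxy]-6-methyldeca-2,6,9-trienoate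
Conditions: NBS, Me2S, CH2Cl2, 0 °C → rt
Reagents that add atoms: N-bromosuccinimide, O=C1CCC(=O)N1Br
Why: Corey–Kim-type activation of the allylic alcohol and SN2′ attack of bromide give the (Z)-2-(bromomethyl)enoate with the C4 substituent trans to the ester.

Step 13
Reactants: 19 3-methylbut-3-en-1-ol
Product: 20 3-methylbut-3-enal
Conditions: Dess–Martin periodinane, NaHCO3, CH2Cl2, 0 °C → rt; filtered solution used at once
Reagents that add atoms: none
Why: Buffered Dess–Martin oxidation gives the β,γ-unsaturated aldehyde without isomerisation to prenal, provided it is used immediately.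

Step 14
Reactants: 21 tiglic acid
Product: 22 (E)-2-methylbut-2-en-1-ol
Conditions: LiAlH4, Et2O, 0 °C → rt
Reagents that add atoms: none
Why: Hydride reduction of the acid gives the allylic alcohol with the E trisubstituted olefin intact.

Step 15
Reactants: 22 tiglyl alcohol
Product: 23 [(2R,3R)-2,3-dimethyloxiran-2-yl]methanol
Conditions: Ti(OiPr)4 (10 mol%), D-(−)-diethyl tartrate (12 mol%), t-BuOOH, 4 Å sieves, CH2Cl2, −20 °C
Reagents that add atoms: tert-butyl hydroperoxide, CC(C)(C)OO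
Why: Katsuki–Sharpless asymmetric epoxidation with D-(−)-tartrate gives the (2R,3R) epoxide, the mirror image of the (2S,3S) product that E-allylic alcohols give with L-(+)-tartrate.

Step 16
Reactants: 23 epoxy alcohol
Product: 24 (2S,3R)-2,3-dimethyloxirane-2-carboxylic acid
Conditions: RuCl3·H2O (2 mol%), NaIO4 (3 equiv), CCl4/MeCN/H2O, 0 °C → rt
Reagents that add atoms: water, O (enters through the aldehyde hydrate); sodium periodate, [Na+].[O-]I(=O)(=O)=O (terminal oxidant)
Why: RuO4-catalysed (Sharpless) oxidation takes the primary alcohol to the acid without opening the epoxide; the C2 descriptor changes from R to S only because the carboxyl now outranks C3.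

Step 17
Reactants: 18 (Z)-allyl bromide; 20 3-methylbut-3-enal
Product: 26 methyl (3S,4S)-3-{(1R,2S,3Z)-1-[(tert-butyldimethylsilyl)oxy]-2-[(4-methoxybenzyl)oxy]-3-methylhepta-3,6-dien-1-yl}-4-hydroxy-6-methyl-2-methylidenehept-6-enoate, via allylindium dibromide 25 (not isolated)
Conditions: In powder (1.5 equiv), 20 (3 equiv), THF/H2O (1:1), rt
Reagents that add atoms: none
Why: Intermolecular Barbier carbonyl allylation through the γ-carbon in a chair transition state: the Z allyl geometry gives the 3,4-syn adduct (the future cis lactone), and with the C–H of the silyloxy carbon eclipsing the olefin (A(1,3) strain) the aldehyde adds anti to the C–OSi bond (Felkin–Anh-type, the sense of Kishi's rule), setting target C3a (S) and C11a (S).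

Step 18
Reactants: 26 hydroxy ester
Product: 27 (4S,5S)-4-{(1R,2S,3Z)-1-[(tert-butyldimethylsilyl)oxy]-2-[(4-methoxybenzyl)oxy]-3-methylhepta-3,6-dien-1-yl}-3-methylidene-5-(2-methylprop-2-en-1-yl)oxolan-2-one
Conditions: PPTS (cat.), toluene, 60 °C
Reagents that add atoms: none
Why: Acid-catalysed lactonisation of the only free hydroxyl onto the acrylate ester closes the cis-fused α-methylene-γ-butyrolactone without touching the silyl or PMB ethers.

Step 19
Reactants: 27 diene lactone
Product: 28 (3aS,4R,5S,6Z,9Z,11aS)-4-[(tert-butyldimethylsilyl)oxy]-5-[(4-methoxybenzyl)oxy]-6,10-dimethyl-3-methylidene-3a,4,5,8,11,11a-hexahydrocyclodeca[b]furan-2(3H)-one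
Conditions: second-generation Hoveyda–Grubbs catalyst (H2IMes)Cl2Ru(=CH-C6H4-2-OiPr) (10 mol%, two portions), 1,4-benzoquinone (20 mol%), toluene (0.5 mM), 80 °C
Reagents that add atoms: none
Why: Ring-closing metathesis starts at the terminal vinyl group and closes onto the unhindered methallyl olefin; the ten-membered ring with its existing Z olefin and cis lactone should favour the Z trisubstituted C9=C10 bond, the electron-poor methylene lactone reacts far more slowly, and benzoquinone suppresses hydride-induced migration of the skipped diene.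

Step 20
Reactants: 28 macrocyclic silyl ether
Product: 29 (3aR,4R,5S,6Z,9Z,11aS)-4-hydroxy-5-[(4-methoxybenzyl)oxy]-6,10-dimethyl-3-methylidene-3a,4,5,8,11,11a-hexahydrocyclodeca[b]furan-2(3H)-one (the 3a descriptor changes by CIP ranking only)
Conditions: HF·pyridine, pyridine, THF, 0 °C → rt; used directly
Reagents that add atoms: none
Why: Buffered, mildly acidic fluoride desilylation frees C4‑OH without base, so neither translactonisation to the C4 oxygen nor conjugate addition to the methylene lactone occurs, and the PMB ether is inert.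

Step 21
Reactants: 29 macrocyclic alcohol; 24 epoxy acid
Product: 31 (3aS,4R,5S,6Z,9Z,11aS)-5-[(4-methoxybenzyl)oxy]-6,10-dimethyl-3-methylidene-2-oxo-2,3,3a,4,5,8,11,11a-octahydrocyclodeca[b]furan-4-yl (2S,3R)-2,3-dimethyloxirane-2-carboxylate, via mixed 2,4,6-trichlorobenzoic anhydride 30 (not isolated)
Conditions: 24, 2,4,6-trichlorobenzoyl chloride, Et3N, toluene, rt; then 29, DMAP, toluene, rt
Reagents that add atoms: none
Why: Yamaguchi esterification couples the hindered α-quaternary glycidic acid to the secondary alcohol; doing this while C5 is still a PMB ether rules out acyl migration.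

Step 22
Reactants: 31 PMB ether ester
Product: 32 (3aS,4R,5S,6Z,9Z,11aS)-5-hydroxy-6,10-dimethyl-3-methylidene-2-oxo-2,3,3a,4,5,8,11,11a-octahydrocyclodeca[b]furan-4-yl (2S,3R)-2,3-dimethyloxirane-2-carboxylate
Conditions: DDQ, CH2Cl2/pH 7 buffer (10:1), 0 °C
Reagents that add atoms: none
Why: Oxidative PMB cleavage by DDQ at neutral pH spares the epoxy ester, the methylene lactone and the skipped diene.

Step 23
Reactants: 32 allylic alcohol
Product: 33 (3aS,4R,5S,6Z,9Z,11aS)-5-(acetyloxy)-6,10-dimethyl-3-methylidene-2-oxo-2,3,3a,4,5,8,11,11a-octahydrocyclodeca[b]furan-4-yl (2S,3R)-2,3-dimethyloxirane-2-carboxylate (target)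
Conditions: Ac2O, pyridine, DMAP (cat.), CH2Cl2, 0 °C → rt
Reagents that add atoms: acetic anhydride, CC(=O)OC(C)=O
Why: DMAP-catalysed acetylation of the last free hydroxyl gives the target; the hindered epoxy ester does not migrate under these conditions.

**Compound list**
1 | methyl (4R)-2,2-dimethyl-1,3-dioxolane-4-carboxylate | CC1(C)OC[C@@H](O1)C(=O)OC | starting material
2 | (4R)-N-methoxy-N,2,2-trimethyl-1,3-dioxolane-4-carboxamide | CC1(C)OC[C@@H](O1)C(=O)N(C)OC | intermediate
3 | ethynyltrimethylsilane | C#C[Si](C)(C)C | starting material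
4 | lithium (trimethylsilyl)acetylide | [Li]C#C[Si](C)(C)C | intermediate
5 | 1-[(4R)-2,2-dimethyl-1,3-dioxolan-4-yl]-3-(trimethylsilyl)prop-2-yn-1-one | CC1(C)OC[C@@H](O1)C(=O)C#C[Si](C)(C)C | intermediate
6 | (1S)-1-[(4R)-2,2-dimethyl-1,3-dioxolan-4-yl]-3-(trimethylsilyl)prop-2-yn-1-ol | CC1(C)OC[C@@H](O1)[C@@H](O)C#C[Si](C)(C)C | intermediate
7 | (1S)-1-[(4R)-2,2-dimethyl-1,3-dioxolan-4-yl]prop-2-yn-1-ol | CC1(C)OC[C@@H](O1)[C@@H](O)C#C | intermediate
8 | allyl bromide (3-bromoprop-1-ene) | C=CCBr | starting material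
9 | cyclic vinylmagnesium alkoxide, (5S)-5-[(4R)-2,2-dimethyl-1,3-dioxolan-4-yl]-4-methyl-2,5-dihydro-1,2-oxamagnesole | CC1(C)OC[C@@H](O1)[C@H]2O[Mg]C=C2C | intermediate
10 | (1S,2Z)-1-[(4R)-2,2-dimethyl-1,3-dioxolan-4-yl]-2-methylhexa-2,5-dien-1-ol | CC1(C)OC[C@@H](O1)[C@@H](O)/C(C)=C\CC=C | intermediate
11 | (4R)-4-{(1S,2Z)-1-[(4-methoxybenzyl)oxy]-2-methylhexa-2,5-dien-1-yl}-2,2-dimethyl-1,3-dioxolane | CC1(C)OC[C@@H](O1)[C@@H](OCc2ccc(OC)cc2)/C(C)=C\CC=C | intermediate
12 | (2R,3S,4Z)-3-[(4-methoxybenzyl)oxy]-4-methylocta-4,7-diene-1,2-diol | OC[C@@H](O)[C@@H](OCc1ccc(OC)cc1)/C(C)=C\CC=C | intermediate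
13 | (2R,3S,4Z)-1,2-bis[(tert-butyldimethylsilyl)oxy]-3-[(4-methoxybenzyl)oxy]-4-methylocta-4,7-diene | CC(C)(C)[Si](C)(C)OC[C@@H](O[Si](C)(C)C(C)(C)C)[C@@H](OCc1ccc(OC)cc1)/C(C)=C\CC=C | intermediate
14 | (2R,3S,4Z)-2-[(tert-butyldimethylsilyl)oxy]-3-[(4-methoxybenzyl)oxy]-4-methylocta-4,7-dien-1-ol | OC[C@@H](O[Si](C)(C)C(C)(C)C)[C@@H](OCc1ccc(OC)cc1)/C(C)=C\CC=C | intermediate
15 | (2S,3S,4Z)-2-[(tert-butyldimethylsilyl)oxy]-3-[(4-methoxybenzyl)oxy]-4-methylocta-4,7-dienal | O=C[C@@H](O[Si](C)(C)C(C)(C)C)[C@@H](OCc1ccc(OC)cc1)/C(C)=C\CC=C | intermediate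
16 | methyl acrylate | C=CC(=O)OC | starting material
17 | methyl (3RS,4R,5S,6Z)-4-[(tert-butyldimethylsilyl)oxy]-3-hydroxy-5-[(4-methoxybenzyl)oxy]-6-methyl-2-methylidenedeca-6,9-dienoate | C=C(C(=O)OC)C(O)[C@@H](O[Si](C)(C)C(C)(C)C)[C@@H](OCc1ccc(OC)cc1)/C(C)=C\CC=C | intermediate
18 | methyl (2Z,4R,5S,6Z)-2-(bromomethyl)-4-[(tert-butyldimethylsilyl)oxy]-5-[(4-methoxybenzyl)oxy]-6-methyldeca-2,6,9-trienoate | COC(=O)/C(CBr)=C/[C@@H](O[Si](C)(C)C(C)(C)C)[C@@H](OCc1ccc(OC)cc1)/C(C)=C\CC=C | intermediate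
19 | 3-methylbut-3-en-1-ol | CC(=C)CCO | starting material
20 | 3-methylbut-3-enal | CC(=C)CC=O | intermediate
21 | tiglic acid, (E)-2-methylbut-2-enoic acid | C/C=C(\C)C(=O)O | starting material
22 | (E)-2-methylbut-2-en-1-ol | C/C=C(\C)CO | intermediate
23 | [(2R,3R)-2,3-dimethyloxiran-2-yl]methanol | OC[C@@]1(C)O[C@@H]1C | intermediate
24 | (2S,3R)-2,3-dimethyloxirane-2-carboxylic acid | OC(=O)[C@@]1(C)O[C@@H]1C | intermediate
25 | allylindium dibromide derived from 18 | COC(=O)/C(C[In](Br)Br)=C/[C@@H](O[Si](C)(C)C(C)(C)C)[C@@H](OCc1ccc(OC)cc1)/C(C)=C\CC=C | intermediate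
26 | methyl (3S,4S)-3-{(1R,2S,3Z)-1-[(tert-butyldimethylsilyl)oxy]-2-[(4-methoxybenzyl)oxy]-3-methylhepta-3,6-dien-1-yl}-4-hydroxy-6-methyl-2-methylidenehept-6-enoate | C=C(C(=O)OC)[C@@H]([C@@H](O)CC(C)=C)[C@@H](O[Si](C)(C)C(C)(C)C)[C@@H](OCc1ccc(OC)cc1)/C(C)=C\CC=C | intermediate
27 | (4S,5S)-4-{(1R,2S,3Z)-1-[(tert-butyldimethylsilyl)oxy]-2-[(4-methoxybenzyl)oxy]-3-methylhepta-3,6-dien-1-yl}-3-methylidene-5-(2-methylprop-2-en-1-yl)oxolan-2-one | C=C1C(=O)O[C@@H](CC(C)=C)[C@H]1[C@@H](O[Si](C)(C)C(C)(C)C)[C@@H](OCc2ccc(OC)cc2)/C(C)=C\CC=C | intermediate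
28 | (3aS,4R,5S,6Z,9Z,11aS)-4-[(tert-butyldimethylsilyl)oxy]-5-[(4-methoxybenzyl)oxy]-6,10-dimethyl-3-methylidene-3a,4,5,8,11,11a-hexahydrocyclodeca[b]furan-2(3H)-one | C=C1C(=O)O[C@H]2C/C(C)=C\C/C=C(/C)[C@H](OCc3ccc(OC)cc3)[C@H](O[Si](C)(C)C(C)(C)C)[C@@H]12 | intermediate
29 | (3aR,4R,5S,6Z,9Z,11aS)-4-hydroxy-5-[(4-methoxybenzyl)oxy]-6,10-dimethyl-3-methylidene-3a,4,5,8,11,11a-hexahydrocyclodeca[b]furan-2(3H)-one | C=C1C(=O)O[C@H]2C/C(C)=C\C/C=C(/C)[C@H](OCc3ccc(OC)cc3)[C@H](O)[C@@H]12 | intermediate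
30 | (2S,3R)-2,3-dimethyloxirane-2-carboxylic 2,4,6-trichlorobenzoic anhydride | Clc1cc(Cl)cc(Cl)c1C(=O)OC(=O)[C@@]2(C)O[C@@H]2C | intermediate
31 | (3aS,4R,5S,6Z,9Z,11aS)-5-[(4-methoxybenzyl)oxy]-6,10-dimethyl-3-methylidene-2-oxo-2,3,3a,4,5,8,11,11a-octahydrocyclodeca[b]furan-4-yl (2S,3R)-2,3-dimethyloxirane-2-carboxylate | C=C1C(=O)O[C@H]2C/C(C)=C\C/C=C(/C)[C@H](OCc3ccc(OC)cc3)[C@H](OC(=O)[C@@]4(C)O[C@@H]4C)[C@@H]12 | intermediate
32 | (3aS,4R,5S,6Z,9Z,11aS)-5-hydroxy-6,10-dimethyl-3-methylidene-2-oxo-2,3,3a,4,5,8,11,11a-octahydrocyclodeca[b]furan-4-yl (2S,3R)-2,3-dimethyloxirane-2-carboxylate | C=C1C(=O)O[C@H]2C/C(C)=C\C/C=C(/C)[C@H](O)[C@H](OC(=O)[C@@]3(C)O[C@@H]3C)[C@@H]12 | intermediate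
33 | (3aS,4R,5S,6Z,9Z,11aS)-5-(acetyloxy)-6,10-dimethyl-3-methylidene-2-oxo-2,3,3a,4,5,8,11,11a-octahydrocyclodeca[b]furan-4-yl (2S,3R)-2,3-dimethyloxirane-2-carboxylate | C=C1C(=O)O[C@H]2C/C(C)=C\C/C=C(/C)[C@H](OC(C)=O)[C@H](OC(=O)[C@@]3(C)O[C@@H]3C)[C@@H]12 | target

**Step count**
Total steps: 23. Longest linear sequence: 19 (steps 1–12, then 17–23); steps 13 and 14–16 are side branches.

**Three steps most likely to fail**

Step 19 (ring-closing metathesis). A strained ten-membered ring with a new trisubstituted olefin may give oligomers, engage the methylene lactone, or isomerise the skipped diene. The fallback sets out from 26 and comes back at 28. It closes the carbocycle before the lactone exists: metathesis of the open hydroxy ester 26 under high dilution, where the ring is not yet constrained by the cis-fused lactone, gives methyl 2-[(1S,2S,4Z,7Z,9S,10R)-10-[(tert-butyldimethylsilyl)oxy]-2-hydroxy-9-[(4-methoxybenzyl)oxy]-4,8-dimethylcyclodeca-4,7-dien-1-yl]prop-2-enoate F1, and PPTS lactonisation of F1 then gives 28.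

Step 17 (Barbier allylation). The syn preference is well founded, but the facial sense relative to the C–OSi centre rests on a transition-state model and could be low or reversed. The fallback sets out from 17 and comes back at 26. It replaces substrate control by catalyst control: acetylation of 17 (Ac2O, pyridine, DMAP) gives methyl (4S,5S,6Z)-3-acetoxy-4-[(tert-butyldimethylsilyl)oxy]-5-[(4-methoxybenzyl)oxy]-6-methyl-2-methylidenedeca-6,9-dienoate F2. SN2′ borylation (bis(pinacolato)diboron, CuCl, LiCl, KOAc, DMF) then gives methyl (2E,4R,5S,6Z)-4-[(tert-butyldimethylsilyl)oxy]-5-[(4-methoxybenzyl)oxy]-6-methyl-2-[(4,4,5,5-tetramethyl-1,3,2-dioxaborolan-2-yl)methyl]deca-2,6,9-trienoate F3. Allylboration of 20 with F3 under a chiral phosphoric acid ((R)-TRIP, toluene, −30 °C → rt, the antipode chosen so that the Re face of 20 is attacked, to be confirmed with both antipodes) runs through a closed chair in which the boronate geometry gives the syn adduct and the catalyst fixes the aldehyde face; hydrolytic work-up gives 26.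

Step 11 (Baylis–Hillman reaction). The hindered α,β-dialkoxy aldehyde may react very slowly, and days with DABCO could epimerise C2 of 15. The fallback sets out from 15 and comes back at 17. It uses a pre-formed nucleophile in place of amine catalysis: methyl propiolate with (i-Bu)2AlH and N-methylmorpholine N-oxide in THF at 0 °C gives methyl 2-(diisobutylalumanyl)prop-2-enoate F4, which adds to 15 within hours at 0 °C → rt and gives 17 directly after work-up.

**Further compounds**
F1 | step 19 | methyl 2-[(1S,2S,4Z,7Z,9S,10R)-10-[(tert-butyldimethylsilyl)oxy]-2-hydroxy-9-[(4-methoxybenzyl)oxy]-4,8-dimethylcyclodeca-4,7-dien-1-yl]prop-2-enoate | C=C(C(=O)OC)[C@H]1[C@@H](O)C/C(C)=C\C/C=C(/C)[C@H](OCc2ccc(OC)cc2)[C@@H]1O[Si](C)(C)C(C)(C)C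
F2 | step 17 | methyl (4S,5S,6Z)-3-acetoxy-4-[(tert-butyldimethylsilyl)oxy]-5-[(4-methoxybenzyl)oxy]-6-methyl-2-methylidenedeca-6,9-dienoate | C=C(C(=O)OC)C(OC(C)=O)[C@@H](O[Si](C)(C)C(C)(C)C)[C@@H](OCc1ccc(OC)cc1)/C(C)=C\CC=C
F3 | step 17 | methyl (2E,4R,5S,6Z)-4-[(tert-butyldimethylsilyl)oxy]-5-[(4-methoxybenzyl)oxy]-6-methyl-2-[(4,4,5,5-tetramethyl-1,3,2-dioxaborolan-2-yl)methyl]deca-2,6,9-trienoate | COC(=O)/C(CB1OC(C)(C)C(C)(C)O1)=C/[C@@H](O[Si](C)(C)C(C)(C)C)[C@@H](OCc2ccc(OC)cc2)/C(C)=C\CC=C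
F4 | step 11 | methyl 2-(diisobutylalumanyl)prop-2-enoate | C=C(C(=O)OC)[Al](CC(C)C)CC(C)C
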